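**Retrosynthetic overview**
1. The C3 ester is made last from triol 23 and epoxy acid 27 (Sharpless epoxidation of (E)-2-methylbut-2-en-1-ol); the 3α,4α-diol comes from a C3=C4 alkene by osmylation anti to the C14 methyl.
2. The C6=C7 enone comes from a C8 enol acetate plus a leaving group on C6 (E1cB); that group replaces, by Barton decarboxylation, the oxidised formyl group that activates the key step.
3. Key disconnection: C5–C10 and C6–C7 together, by an enantioselective iminium-catalysed intramolecular Diels–Alder reaction of the achiral, acyclic tetraenal 13; ring B (the cycloaddition) and ring A (the C1–C4 tether) form in the same step and no ring exists before it.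
4. Enabling feature: in ring B the oxygen-bearing C8 lies between C7 and C9, and C6–C7 and C5–C10 are 1,4-related across C8–C9, the retron of a 2-oxydiene (C7=C8–C9=C10) plus a dienophile (C5=C6); C6 is a CH that can carry a formyl handle for a while, and the Z C3=C4 bond of ring A lies in the tether.
5. 13 is assembled from pent-4-yn-1-ol and the Weinreb amide of 3-hydroxy-3-methylbutanoic acid: carboalumination–iodination, Weinreb ketone synthesis, Stork–Zhao iodo-olefination, enol acetate formation, Stille coupling.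

Key step: step 9

Remark on the chemistry: eudesmane numbering is used in all comments, also for the acyclic precursors (C14 = methyl on C10, C15 = methyl on C4, C11 = carbinol carbon on C7); α is the face of H5 and β the face of C14, so the target is read as 5α-H, 10β-methyl, 3α-acyloxy, 4α-hydroxy.

Step 1
Reactants: 1 ethyl 3-hydroxy-3-methylbutanoate
Product: 2 ethyl 3-methyl-3-[(triethylsilyl)oxy]butanoate
Conditions: Et3SiOTf, 2,6-lutidine, CH2Cl2, −78 to 0 °C
Reagents that add atoms: triethylsilyl trifluoromethanesulfonate, CC[Si](CC)(CC)OS(=O)(=O)C(F)(F)F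
Why: Silylation of a tertiary alcohol with a silyl triflate and a hindered base is routine, and the triethylsilyl ether blocks retro-aldol cleavage and acylation of the future C11 oxygen in the basic steps that follow.

Step 2
Reactants: 2 ethyl 3-methyl-3-[(triethylsilyl)oxy]butanoate
Product: 3 N-methoxy-N-methyl-3-methyl-3-[(triethylsilyl)oxy]butanamide
Conditions: MeNHOMe·HCl, i-PrMgCl, THF, −20 to 0 °C
Reagents that add atoms: N,O-dimethylhydroxylamine hydrochloride, CNOC.Cl
Why: Direct aminolysis of the ester by the chloromagnesium amide of N,O-dimethylhydroxylamine gives the Weinreb amide, which will accept exactly one equivalent of an alkenyllithium.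

Step 3
Reactants: 4 pent-4-yn-1-ol
Product: 6 (E)-5-iodo-4-methylpent-4-en-1-ol, via alkenylalane 5 (not isolated)
Conditions: AlMe3, Cp2ZrCl2 (cat.), CH2Cl2, 0 °C to rt; then I2, THF, −30 to 0 °C
Reagents that add atoms: trimethylaluminium, C[Al](C)C; iodine, [I][I]
Why: Negishi carboalumination adds methyl and aluminium syn across the terminal alkyne with methyl on the internal carbon, and iodinolysis with retention fixes the E trisubstituted alkene that becomes C9=C10 with its C14 methyl.

Step 4
Reactants: 6 (E)-5-iodo-4-methylpent-4-en-1-ol, 3 N-methoxy-N-methyl-3-methyl-3-[(triethylsilyl)oxy]butanamide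
Product: 8 (E)-9-hydroxy-2,6-dimethyl-2-[(triethylsilyl)oxy]non-5-en-4-one, via dilithio species 7 (not isolated)
Conditions: t-BuLi (3 equiv), Et2O, −78 °C; then 3, THF, −78 to 0 °C; aq. NH4Cl
Reagents that add atoms: none
Why: Iodine–lithium exchange on the lithium alkoxide gives a configurationally stable alkenyllithium, whose single addition to the Weinreb amide should give the E enone on work-up (Weinreb ketone synthesis).

Step 5
Reactants: 8 (E)-9-hydroxy-2,6-dimethyl-2-[(triethylsilyl)oxy]non-5-en-4-one
Product: 9 (E)-4,8-dimethyl-6-oxo-8-[(triethylsilyl)oxy]non-4-enal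
Conditions: Dess–Martin periodinane, NaHCO3, CH2Cl2, 0 °C to rt
Reagents that add atoms: none
Why: Periodinane oxidation of the primary alcohol to the aldehyde is neutral and mild enough to spare the enone and the tertiary silyl ether.

Step 6
Reactants: 9 (E)-4,8-dimethyl-6-oxo-8-[(triethylsilyl)oxy]non-4-enal
Product: 10 (5E,9Z)-10-iodo-2,6-dimethyl-2-[(triethylsilyl)oxy]undeca-5,9-dien-4-one
Conditions: EtPPh3I, n-BuLi, THF; I2, −78 °C; NaN(SiMe3)2, −78 °C; then 9, −78 °C
Reagents that add atoms: ethyltriphenylphosphonium iodide, CC[P+](c1ccccc1)(c1ccccc1)c1ccccc1.[I-]; iodine, [I][I]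
Why: The Stork–Zhao olefination with the α-iodoethylidene ylide should attack the aldehyde much faster than the hindered ketone and give the Z 2-iodoalk-2-ene, which sets the Z geometry of the future C3=C4 bond that ring A needs.

Step 7
Reactants: 10 (5E,9Z)-10-iodo-2,6-dimethyl-2-[(triethylsilyl)oxy]undeca-5,9-dien-4-one
Product: 12 (3Z,5E,9Z)-10-iodo-2,6-dimethyl-2-[(triethylsilyl)oxy]undeca-3,5,9-trien-4-yl acetate, via lithium dienolate 11 (not isolated)
Conditions: LiN(SiMe3)2, THF, −78 °C; then Ac2O, −78 to −40 °C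
Reagents that add atoms: acetic anhydride, CC(=O)OC(C)=O
Why: Kinetic deprotonation at the only saturated α-carbon gives the cross-conjugated enolate, Z at the new double bond because the bulky C11 group avoids the alkenyl substituent, and O-acetylation turns it into an acid-tolerant 2-acetoxydiene.

Step 8
Reactants: 12 (3Z,5E,9Z)-10-iodo-2,6-dimethyl-2-[(triethylsilyl)oxy]undeca-3,5,9-trien-4-yl acetate
Product: 13 (2E,4Z,8E,10Z)-10-acetoxy-4,8,12-trimethyl-12-[(triethylsilyl)oxy]trideca-2,4,8,10-tetraenal
Conditions: (E)-Bu3SnCH=CHCHO, Pd2(dba)3 (cat.), AsPh3, CuI, DMF, rt, dark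
Reagents that add atoms: (E)-3-(tributylstannyl)prop-2-enal, CCCC[Sn](CCCC)(CCCC)/C=C/C=O
Why: Stille coupling of an alkenyl iodide with an alkenylstannane proceeds with retention at both partners under neutral conditions, so the 2E,4Z-dienal should be installed without touching the enol acetate.

Step 9
Reactants: 13 (2E,4Z,8E,10Z)-10-acetoxy-4,8,12-trimethyl-12-[(triethylsilyl)oxy]trideca-2,4,8,10-tetraenal
Product: 16 8-acetoxy-6α-formyl-11-[(triethylsilyl)oxy]-5αH,7βH-eudesma-3,8-diene, via iminium ion 14 (not isolated), via cycloadduct iminium ion 15 (not isolated)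
Conditions: (2S,5S)-5-benzyl-2-tert-butyl-3-methylimidazolidin-4-one (20 mol %), CF3CO2H (20 mol %), MeCN/H2O 95:5, 0.02 M, −10 to 4 °C
Reagents that add atoms: none
Why: The secondary amine condenses with the dienal to the (E)-iminium ion 14, whose lowered LUMO lets the C5=C6 bond add across the tethered 2-acetoxydiene C7=C8–C9=C10 in a concerted, asynchronous [4+2] cycloaddition (C5–C10 bond leading), and hydrolysis of 15 returns the catalyst; the closest known reaction type is the imidazolidinone-catalysed enantioselective intramolecular Diels–Alder reaction of trienals that gives trans-fused decalin aldehydes. Ring B is closed by the cycloaddition itself and ring A at the same time through the four-carbon tether C1–C4 (type 1 intramolecular mode, diene terminus C10 and dienophile carbon C5 joined), the Z C3=C4 bond holding C2 and C5 on the same side. C10 (quaternary) and C5 are set relative to each other by the endo transition state (iminium group under the diene, tether exo) together with the E geometry of C9=C10 and of C5=C6, which places the C14 methyl anti to H5 (trans ring fusion). Their absolute sense comes from the catalyst, whose benzyl and tert-butyl groups shield the Re face of C5 in the (E)-iminium ion so that the diene adds to the Si face (5α-H, 10β-methyl); C6 and C7 are also set (both substituents α) but are erased in step 12. The step needs endo selectivity, facial selectivity and a Z C3=C4 bond: the terminal iminium group secures endo addition, the catalyst secures the face, and an E isomer at C3=C4 cannot close ring A and so does not lead to a wrong cycloadduct.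

Step 10
Reactants: 16 8-acetoxy-6α-formyl-11-[(triethylsilyl)oxy]-5αH,7βH-eudesma-3,8-diene
Product: 17 8-acetoxy-11-[(triethylsilyl)oxy]-5αH,7βH-eudesma-3,8-diene-6α-carboxylic acid
Conditions: NaClO2, NaH2PO4, 2-methylbut-2-ene, t-BuOH/H2O, 0 °C to rt
Reagents that add atoms: sodium chlorite, [Na+].[O-]Cl=O
Why: Pinnick oxidation should convert the aldehyde into the acid without touching the alkenes or the enol acetate, because the hypochlorous acid by-product is scavenged by 2-methylbut-2-ene.

Step 11
Reactants: 17 8-acetoxy-11-[(triethylsilyl)oxy]-5αH,7βH-eudesma-3,8-diene-6α-carboxylic acid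
Product: 19 8-acetoxy-6β-(pyridin-2-ylsulfanyl)-11-[(triethylsilyl)oxy]-5αH,7βH-eudesma-3,8-diene, via thiohydroxamate ester 18 (not isolated)
Conditions: 1-hydroxypyridine-2(1H)-thione, N,N'-dicyclohexylcarbodiimide, DMAP (cat.), CH2Cl2, 0 °C to rt, dark; then hν (tungsten lamp), rt
Reagents that add atoms: 1-hydroxypyridine-2(1H)-thione, ON1C=CC=CC1=S
Why: Barton decarboxylation: photolysis of the O-acyl thiohydroxamate releases CO2 and a C6 radical that attacks the thiocarbonyl sulfur of a second ester molecule in a chain, so the carboxyl is exchanged for a pyridin-2-ylsulfanyl leaving group, expected anti to the bulky C7 substituent although either C6 epimer serves.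

Step 12
Reactants: 19 8-acetoxy-6β-(pyridin-2-ylsulfanyl)-11-[(triethylsilyl)oxy]-5αH,7βH-eudesma-3,8-diene
Product: 21 11-[(triethylsilyl)oxy]-5αH-eudesma-3,6-dien-8-one, via sulfanyl ketone 20 (not isolated)
Conditions: K2CO3, MeOH, 0 °C to rt; then DBU, rt
Reagents that add atoms: none
Why: Methanolysis of the enol acetate unveils the C8 ketone, and the C6 sulfide, now β to it, should leave by E1cB elimination (retro-thia-Michael reaction), which can only place the double bond at C6=C7, erases the C6 and C7 stereocentres and is mild enough to leave the γ-hydrogen at C5 in place.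

Step 13
Reactants: 21 11-[(triethylsilyl)oxy]-5αH-eudesma-3,6-dien-8-one
Product: 22 3α,4α-dihydroxy-11-[(triethylsilyl)oxy]-5αH-eudesm-6-en-8-one
Conditions: OsO4 (cat.), N-methylmorpholine N-oxide, acetone/H2O, 0 °C to rt
Reagents that add atoms: osmium tetroxide, O=[Os](=O)(=O)=O; N-methylmorpholine N-oxide, C[N+]1([O-])CCOCC1
Why: Upjohn dihydroxylation should pick the electron-rich trisubstituted C3=C4 bond over the hindered, electron-poor enone and add syn from the α face, opposite the axial C14 methyl, which sets C3 and C4 together (3α,4α-diol, C15 axial).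

Step 14
Reactants: 22 3α,4α-dihydroxy-11-[(triethylsilyl)oxy]-5αH-eudesm-6-en-8-one
Product: 23 3α,4α,11-trihydroxy-5αH-eudesm-6-en-8-one
Conditions: HF·pyridine, pyridine, THF, 0 °C to rt
Reagents that add atoms: none
Why: Buffered fluoride cleaves the tertiary triethylsilyl ether without strong base or strong acid, so the C5 hydrogen and the tertiary allylic alcohol are not put at risk.

Step 15
Reactants: 24 (E)-2-methylbut-2-en-1-ol
Product: 25 [(2R,3R)-2,3-dimethyloxiran-2-yl]methanol
Conditions: Ti(OiPr)4 (cat.), D-(−)-diethyl tartrate, t-BuOOH, 4 Å molecular sieves, CH2Cl2, −20 °C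
Reagents that add atoms: tert-butyl hydroperoxide, CC(C)(C)OO
Why: Sharpless asymmetric epoxidation delivers oxygen syn to both carbons of the E allylic alcohol on the face dictated by the tartrate, D-(−)-tartrate giving the 2R,3R epoxide, which fixes both stereocentres of the acyl group.

Step 16
Reactants: 25 [(2R,3R)-2,3-dimethyloxiran-2-yl]methanol
Product: 27 (2S,3R)-2,3-dimethyloxirane-2-carboxylic acid, via epoxy aldehyde 26 (not isolated)
Conditions: RuCl3 (cat.), NaIO4, CCl4/MeCN/H2O, rt
Reagents that add atoms: water, O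
Why: Ruthenium tetroxide generated in the flask oxidises the primary alcohol through the aldehyde hydrate to the acid without opening the epoxide or touching its stereocentres (the C2 descriptor changes only because the priorities change).

Step 17
Reactants: 23 3α,4α,11-trihydroxy-5αH-eudesm-6-en-8-one, 27 (2S,3R)-2,3-dimethyloxirane-2-carboxylic acid
Product: 29 4α,11-dihydroxy-8-oxo-5αH-eudesm-6-en-3α-yl (2S,3R)-2,3-dimethyloxirane-2-carboxylate, via mixed anhydride 28 (not isolated)
Conditions: 2,4,6-trichlorobenzoyl chloride, Et3N, THF, 0 °C to rt (27 only); then 23, DMAP, toluene, rt to 40 °C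
Reagents that add atoms: none
Why: Yamaguchi esterification activates the hindered glycidic acid as a mixed anhydride and DMAP should transfer the acyl group to the only secondary hydroxyl (C3), the two tertiary hydroxyls being inert, with no change at any stereocentre.

**Compound list**
1 | ethyl 3-hydroxy-3-methylbutanoate | CCOC(=O)CC(C)(C)O | starting material
2 | ethyl 3-methyl-3-[(triethylsilyl)oxy]butanoate | CCOC(=O)CC(C)(C)O[Si](CC)(CC)CC | intermediate
3 | N-methoxy-N-methyl-3-methyl-3-[(triethylsilyl)oxy]butanamide | CON(C)C(=O)CC(C)(C)O[Si](CC)(CC)CC | intermediate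
4 | pent-4-yn-1-ol | C#CCCCO | starting material
5 | alkenylalane: dimethyl[(E)-5-(dimethylalumanyloxy)-2-methylpent-1-en-1-yl]alumane | C[Al](C)/C=C(\C)CCCO[Al](C)C | intermediate
6 | (E)-5-iodo-4-methylpent-4-en-1-ol | OCCC/C(C)=C/I | intermediate
7 | dilithio species: lithium (E)-5-lithio-4-methylpent-4-en-1-olate | [Li]OCCC/C(C)=C/[Li] | intermediate
8 | (E)-9-hydroxy-2,6-dimethyl-2-[(triethylsilyl)oxy]non-5-en-4-one | OCCC/C(C)=C/C(=O)CC(C)(C)O[Si](CC)(CC)CC | intermediate
9 | (E)-4,8-dimethyl-6-oxo-8-[(triethylsilyl)oxy]non-4-enal | O=CCC/C(C)=C/C(=O)CC(C)(C)O[Si](CC)(CC)CC | intermediate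
10 | (5E,9Z)-10-iodo-2,6-dimethyl-2-[(triethylsilyl)oxy]undeca-5,9-dien-4-one | I/C(C)=C\CC/C(C)=C/C(=O)CC(C)(C)O[Si](CC)(CC)CC | intermediate
11 | lithium (3Z,5E,9Z)-10-iodo-2,6-dimethyl-2-[(triethylsilyl)oxy]undeca-3,5,9-trien-4-olate | I/C(C)=C\CC/C(C)=C/C(O[Li])=C/C(C)(C)O[Si](CC)(CC)CC | intermediate
12 | (3Z,5E,9Z)-10-iodo-2,6-dimethyl-2-[(triethylsilyl)oxy]undeca-3,5,9-trien-4-yl acetate | I/C(C)=C\CC/C(C)=C/C(OC(C)=O)=C/C(C)(C)O[Si](CC)(CC)CC | intermediate
13 | (2E,4Z,8E,10Z)-10-acetoxy-4,8,12-trimethyl-12-[(triethylsilyl)oxy]trideca-2,4,8,10-tetraenal | O=C/C=C/C(C)=C\CC/C(C)=C/C(OC(C)=O)=C/C(C)(C)O[Si](CC)(CC)CC | intermediate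
14 | iminium trifluoroacetate of 13 with the imidazolidinone catalyst | C(=[N+]1[C@H](C(C)(C)C)N(C)C(=O)[C@@H]1Cc1ccccc1)/C=C/C(C)=C\CC/C(C)=C/C(OC(C)=O)=C/C(C)(C)O[Si](CC)(CC)CC.[O-]C(=O)C(F)(F)F | intermediate
15 | iminium trifluoroacetate of cycloadduct 16 with the catalyst | C(=[N+]1[C@H](C(C)(C)C)N(C)C(=O)[C@@H]1Cc1ccccc1)[C@H]1[C@@H](C(C)(C)O[Si](CC)(CC)CC)C(OC(C)=O)=C[C@@]2(C)CCC=C(C)[C@H]12.[O-]C(=O)C(F)(F)F | intermediate
16 | 8-acetoxy-6α-formyl-11-[(triethylsilyl)oxy]-5αH,7βH-eudesma-3,8-diene | O=C[C@H]1[C@@H](C(C)(C)O[Si](CC)(CC)CC)C(OC(C)=O)=C[C@@]2(C)CCC=C(C)[C@H]12 | intermediate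
17 | 8-acetoxy-11-[(triethylsilyl)oxy]-5αH,7βH-eudesma-3,8-diene-6α-carboxylic acid | OC(=O)[C@H]1[C@@H](C(C)(C)O[Si](CC)(CC)CC)C(OC(C)=O)=C[C@@]2(C)CCC=C(C)[C@H]12 | intermediate
18 | 2-thioxopyridin-1(2H)-yl ester of 17 (O-acyl thiohydroxamate) | S=C1C=CC=CN1OC(=O)[C@H]1[C@@H](C(C)(C)O[Si](CC)(CC)CC)C(OC(C)=O)=C[C@@]2(C)CCC=C(C)[C@H]12 | intermediate
19 | 8-acetoxy-6β-(pyridin-2-ylsulfanyl)-11-[(triethylsilyl)oxy]-5αH,7βH-eudesma-3,8-diene | c1ccnc(c1)S[C@@H]1[C@@H](C(C)(C)O[Si](CC)(CC)CC)C(OC(C)=O)=C[C@@]2(C)CCC=C(C)[C@H]12 | intermediate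
20 | 6β-(pyridin-2-ylsulfanyl)-11-[(triethylsilyl)oxy]-5αH,7βH-eudesm-3-en-8-one | c1ccnc(c1)S[C@@H]1[C@@H](C(C)(C)O[Si](CC)(CC)CC)C(=O)C[C@@]2(C)CCC=C(C)[C@H]12 | intermediate
21 | 11-[(triethylsilyl)oxy]-5αH-eudesma-3,6-dien-8-one | CC(C)(O[Si](CC)(CC)CC)C1=C[C@H]2C(C)=CCC[C@]2(C)CC1=O | intermediate
22 | 3α,4α-dihydroxy-11-[(triethylsilyl)oxy]-5αH-eudesm-6-en-8-one | O[C@@H]1CC[C@]2(C)CC(=O)C(C(C)(C)O[Si](CC)(CC)CC)=C[C@H]2[C@]1(C)O | intermediate
23 | 3α,4α,11-trihydroxy-5αH-eudesm-6-en-8-one | O[C@@H]1CC[C@]2(C)CC(=O)C(C(C)(C)O)=C[C@H]2[C@]1(C)O | intermediate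
24 | (E)-2-methylbut-2-en-1-ol | C/C=C(\C)CO | starting material
25 | [(2R,3R)-2,3-dimethyloxiran-2-yl]methanol | C[C@H]1O[C@]1(C)CO | intermediate
26 | (2S,3R)-2,3-dimethyloxirane-2-carbaldehyde | C[C@H]1O[C@]1(C)C=O | intermediate
27 | (2S,3R)-2,3-dimethyloxirane-2-carboxylic acid | C[C@H]1O[C@]1(C)C(=O)O | intermediate
28 | (2S,3R)-2,3-dimethyloxirane-2-carboxylic 2,4,6-trichlorobenzoic anhydride | C[C@H]1O[C@]1(C)C(=O)OC(=O)c1c(Cl)cc(Cl)cc1Cl | intermediate
29 | 4α,11-dihydroxy-8-oxo-5αH-eudesm-6-en-3α-yl (2S,3R)-2,3-dimethyloxirane-2-carboxylate | C[C@H]1O[C@]1(C)C(=O)O[C@@H]1CC[C@]2(C)CC(=O)C(C(C)(C)O)=C[C@H]2[C@]1(C)O | target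

Total step count: 17. Longest linear sequence: 14 steps (steps 1 and 2, then 4 to 14, then 17).

**Steps most likely to fail**

Step 9. The cycloaddition may be slow because the fully substituted diene terminus C10 must bond to the β-carbon of a dienal iminium ion that is less electrophilic than a simple enal iminium ion; endo or facial selectivity may erode, and the enol acetate or silyl ether may hydrolyse in the aqueous acidic medium. The fallback sets out from 12 and uses a chiral-auxiliary, Lewis-acid cycloaddition. A Heck reaction of 12 with (S)-3-acryloyl-4-benzyloxazolidin-2-one (Pd(OAc)2, P(o-tol)3, Et3N, MeCN, 60 °C) should give (S)-4-benzyl-3-[(2E,4Z,8E,10Z)-10-acetoxy-4,8,12-trimethyl-12-(triethylsilyloxy)trideca-2,4,8,10-tetraenoyl]oxazolidin-2-one F1. Me2AlCl (CH2Cl2, −30 °C) should then give the endo cycloadduct imide F2, the benzyl group of the chelated s-cis imide shielding the Re face of C5 so that the same Si-face addition results. LiOH/H2O2 (THF/H2O, 0 °C, Na2SO3 quench) releases the auxiliary and returns to the route at acid 17.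

Step 11. The radical chain may be inefficient at the hindered secondary C6 radical, and the light- and acid-sensitive thiohydroxamate ester may decompose before transfer. The fallback sets out from aldehyde 16 and removes the formyl group directly. Tsuji–Wilkinson decarbonylation (RhCl(PPh3)3, 1.05 equiv, toluene, 110 °C) should give 8-acetoxy-11-[(triethylsilyl)oxy]-5αH,7βH-eudesma-3,8-diene F3; methanolysis (K2CO3, MeOH) gives 11-[(triethylsilyl)oxy]-5αH,7αH-eudesm-3-en-8-one F4 after equilibration at C7. Dehydrogenation with IBX (DMSO/toluene, 70 °C) can only introduce the C6=C7 bond, because C9 is flanked by the quaternary C10, and returns to the route at enone 21.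

Step 17. Acyl transfer from the α-quaternary glycidic mixed anhydride to the axial C3 hydroxyl next to a tertiary carbinol may be sluggish, and the activated acid may decompose in the meantime. The fallback sets out from 23 and 28 and activates the diol instead of the acid: 23 and Bu2SnO (toluene, reflux, removal of water) should give the 3α,4α-O-dibutylstannylene acetal F5, whose secondary oxygen is the more nucleophilic one and should take the acyl group from 28 at rt, returning to the route at target 29.

Further compounds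
F1 | step 9 | (S)-4-benzyl-3-[(2E,4Z,8E,10Z)-10-acetoxy-4,8,12-trimethyl-12-(triethylsilyloxy)trideca-2,4,8,10-tetraenoyl]oxazolidin-2-one | O=C1OC[C@H](Cc2ccccc2)N1C(=O)/C=C/C(C)=C\CC/C(C)=C/C(OC(C)=O)=C/C(C)(C)O[Si](CC)(CC)CC
F2 | step 9 | cycloadduct imide: (S)-4-benzyl-3-{8-acetoxy-11-[(triethylsilyl)oxy]-5αH,7βH-eudesma-3,8-diene-6α-carbonyl}oxazolidin-2-one | O=C1OC[C@H](Cc2ccccc2)N1C(=O)[C@H]1[C@@H](C(C)(C)O[Si](CC)(CC)CC)C(OC(C)=O)=C[C@@]2(C)CCC=C(C)[C@H]12
F3 | step 11 | 8-acetoxy-11-[(triethylsilyl)oxy]-5αH,7βH-eudesma-3,8-diene | C1[C@@H](C(C)(C)O[Si](CC)(CC)CC)C(OC(C)=O)=C[C@@]2(C)CCC=C(C)[C@H]12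
F4 | step 11 | 11-[(triethylsilyl)oxy]-5αH,7αH-eudesm-3-en-8-one | C1[C@H](C(C)(C)O[Si](CC)(CC)CC)C(=O)C[C@@]2(C)CCC=C(C)[C@H]12
F5 | step 17 | 3α,4α-O-dibutylstannylene acetal of 23 | CCCC[Sn]1(CCCC)O[C@@H]2CC[C@]3(C)CC(=O)C(C(C)(C)O)=C[C@H]3[C@]2(C)O1
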